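The route rests on disconnecting the C5–C6 bond that joins the spiro carbon to the enone carbonyl of the 2-oxaspiro[4.5]decene core (spiro numbering). The feature exploited is that quaternary C5 carries both the ring ketone C6 and the lactone arm C4H2–C3(=O)–O2–C1: two carbonyls flanking one carbon, both derivable from CO. In one operation a palladium-catalysed double carbonylation converts an acyclic (Z)-vinyl iodide bearing a 1,1-disubstituted alkene and a free bis-allylic carbinol into the complete cyclohexenone spirolactone: CO insertion, 6-exo acylpalladation (C5–C6, quaternary stereocentre), second CO insertion, lactonisation. The carbinol centres C9 and C1 are set beforehand by catalytic asymmetric additions; a final cross-metathesis finishes the side chain.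

Key step: step 7

Numbering: target atoms are numbered as in 2-oxaspiro[4.5]decane (C1 lactone carbinol carbon, O2, C3 lactone carbonyl, C4, spiro C5, ketone C6, C7=C8, C9 acetoxy carbon, C10).

Remark: the facial senses of the two binaphthol-based titanium catalysts are taken by analogy with simple aldehydes ((S)-BINOL with allylstannanes: Si face; (R)-H8-BINOL with organoaluminium reagents: Re face); should either prove opposite, the antipodal ligand is used.

Step 1
Reactants: 1 2-methylprop-2-en-1-ol (methallyl alcohol)
Product: 4 triethyl({2-[(tributylstannyl)methyl]prop-2-en-1-yl}oxy)silane, via dilithio dianion 2 (not isolated), via lithium alkoxide stannane 3 (not isolated)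
Conditions: n-BuLi (2.2 equiv), TMEDA, Et2O–hexane, 0 °C to rt; Bu3SnCl (1.0 equiv), −78 to 0 °C; Et3SiCl (1.1 equiv), 0 °C to rt
Reagents that add atoms: tributyltin chloride, CCCC[Sn](Cl)(CCCC)CCCC; chlorotriethylsilane, CC[Si](Cl)(CC)CC
Why: Double deprotonation of methallyl alcohol gives the trimethylenemethane-type dianion, whose carbanion is stannylated first and whose remaining lithium alkoxide is then O-silylated in the same flask (sequential dianion trapping).

Step 2
Reactants: 5 ethyl (2Z)-3-iodoprop-2-enoate
Product: 6 (2Z)-3-iodoprop-2-enal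
Conditions: iBu2AlH (1.05 equiv), CH2Cl2, −78 °C; MeOH, then aq. KNaC4H4O6 (potassium sodium tartrate), cold; crude solution used at once
Reagents that add atoms: none
Why: Partial reduction of the ester with one equivalent of iBu2AlH at −78 °C should stop at the aldehyde level and, kept cold and acid-free, preserve the Z geometry of the iodoalkene (ester-to-aldehyde reduction).

Step 3
Reactants: 6 (2Z)-3-iodoprop-2-enal; 4 triethyl({2-[(tributylstannyl)methyl]prop-2-en-1-yl}oxy)silane
Product: 7 (1Z,3S)-1-iodo-5-{[(triethylsilyl)oxy]methyl}hexa-1,5-dien-3-ol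
Conditions: (S)-BINOL (20 mol%), Ti(OiPr)4 (10 mol%), 4 Å molecular sieves, CH2Cl2, −20 °C; aq. NaHCO3
Reagents that add atoms: none
Why: Keck asymmetric allylation: the titanium (S)-BINOLate activates the aldehyde and the 2-substituted allylstannane should add through an open transition state to the Si face, setting the (3S)-carbinol that becomes C9 of the target.

Step 4
Reactants: 7 (1Z,3S)-1-iodo-5-{[(triethylsilyl)oxy]methyl}hexa-1,5-dien-3-ol
Product: 8 (1Z,3S)-1-iodo-5-{[(triethylsilyl)oxy]methyl}hexa-1,5-dien-3-yl acetate
Conditions: Ac2O, pyridine, DMAP (cat.), CH2Cl2, 0 °C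
Reagents that add atoms: acetic anhydride, CC(=O)OC(C)=O
Why: DMAP-catalysed acylation of the secondary allylic alcohol installs the acetate of the target early, where it also serves as the group that later prevents butenolide formation at this oxygen.

Step 5
Reactants: 8 (1Z,3S)-1-iodo-5-{[(triethylsilyl)oxy]methyl}hexa-1,5-dien-3-yl acetate
Product: 9 (1Z,3S)-5-formyl-1-iodohexa-1,5-dien-3-yl acetate
Conditions: (COCl)2, DMSO, CH2Cl2, −78 to −40 °C; Et3N, −78 to 0 °C
Reagents that add atoms: none
Why: Direct Swern oxidation of primary triethylsilyl ethers is known, so activated DMSO should convert the labile primary allylic silyl ether into the 2-substituted acrolein in one operation without touching the acetate or the vinyl iodide.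

Step 6
Reactants: 9 (1Z,3S)-5-formyl-1-iodohexa-1,5-dien-3-yl acetate; 10 pent-1-en-4-yne
Product: 12 (1Z,3S,6R,7E)-6-hydroxy-1-iodo-8-methyl-5-methylideneundeca-1,7,10-trien-3-yl acetate, via alkenylalane 11 (not isolated)
Conditions: 10 (1.5 equiv), Me3Al (1.2 equiv), Cp2ZrCl2 (20 mol%), CH2Cl2, 0 °C to rt; then 9, Ti(OiPr)4 (1.5 equiv), (R)-H8-BINOL (10 mol%), toluene–THF, 0 °C; aq. KNaC4H4O6
Reagents that add atoms: trimethylaluminium, C[Al](C)C
Why: Zirconium-catalysed syn-methylalumination (Negishi carboalumination) of the alkyne gives the (E)-alkenylalane regio- and stereoselectively, and its titanium (R)-H8-BINOLate-catalysed 1,2-addition to the Re face of the enal should set the (6R)-carbinol (C1 of the target) together with the E-trisubstituted alkene.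

Step 7
Reactants: 12 (1Z,3S,6R,7E)-6-hydroxy-1-iodo-8-methyl-5-methylideneundeca-1,7,10-trien-3-yl acetate
Product: 16 (1R,5R,9S)-1-[(1E)-2-methylpenta-1,4-dien-1-yl]-3,6-dioxo-2-oxaspiro[4.5]dec-7-en-9-yl acetate, via vinylic acylpalladium iodide 13 (not isolated), via cyclised alkylpalladium iodide 14 (not isolated), via homologated acylpalladium iodide 15 (not isolated)
Conditions: PdCl2(PPh3)2 (5 mol%), Et3N (2 equiv), CO (40 atm), MeCN–benzene (1:1), 0.02 M, 80 °C
Reagents that add atoms: carbon monoxide, [C-]#[O+]
Why: Oxidative addition of zerovalent palladium to the (Z)-vinyl iodide and CO insertion give acylpalladium 13, whose acyl carbon adds syn across the 1,1-disubstituted alkene (6-exo-trig migratory insertion) to forge the C5–C6 bond and the quaternary carbon; the resulting alkylpalladium 14 has no β-hydrogen, inserts a second CO to give 15 and is captured by the neighbouring C1 hydroxyl (5-exo-trig O-acylation) to close the γ-lactone, Et3N taking up HI. The closest known reaction type is the cyclic acylpalladation–carbonylative esterification cascade of (Z)-1-iodo-1,5-dienes (Negishi), here terminated intramolecularly by an alcohol instead of by methanol. The only new stereocentre, spiro C5, is controlled by the C9 acetate: in the envelope-like insertion transition state the acetate and the bulky C1 carbinol arm should both lie pseudo-equatorial while the smaller CH2–Pd arm is axial and syn-coplanar with the acyl–palladium bond, which places C1 cis to the acetate as in the target. Chemoselectivity requires CO insertion to precede Heck-type 5-exo carbopalladation, which the high CO pressure secures, and requires cyclisation to beat O-acylation of the free hydroxyl by 13, which is secured because that would demand an eight-membered lactone. The Z geometry of the iodide holds the acyl group within reach of the alkene and becomes the cis enone, and the acetate on C9 blocks the otherwise fast butenolide closure at that oxygen.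

Step 8
Reactants: 16 (1R,5R,9S)-1-[(1E)-2-methylpenta-1,4-dien-1-yl]-3,6-dioxo-2-oxaspiro[4.5]dec-7-en-9-yl acetate; 17 2-methylbut-3-en-2-ol
Product: 18 target, (1R,5R,9S)-1-[(1E,4E)-6-hydroxy-2,6-dimethylhepta-1,4-dien-1-yl]-3,6-dioxo-2-oxaspiro[4.5]dec-7-en-9-yl acetate
Conditions: 17 (10 equiv), second-generation Hoveyda–Grubbs catalyst (5 mol%), CH2Cl2, 40 °C
Reagents that add atoms: none
Why: Olefin cross-metathesis of the terminal alkene with the hindered tertiary allylic alcohol, which does not homodimerise, should be E-selective for steric reasons, while the cis enone and the trisubstituted alkene are inert.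

Compound list
1 | 2-methylprop-2-en-1-ol | C=C(C)CO | starting material
2 | dilithio dianion of 1 (lithium 2-(lithiomethyl)prop-2-en-1-olate) | [Li]CC(=C)CO[Li] | intermediate (not isolated)
3 | lithium 2-[(tributylstannyl)methyl]prop-2-en-1-olate | CCCC[Sn](CCCC)(CCCC)CC(=C)CO[Li] | intermediate (not isolated)
4 | triethyl({2-[(tributylstannyl)methyl]prop-2-en-1-yl}oxy)silane | CCCC[Sn](CCCC)(CCCC)CC(=C)CO[Si](CC)(CC)CC | intermediate
5 | ethyl (2Z)-3-iodoprop-2-enoate | CCOC(=O)/C=C\I | starting material
6 | (2Z)-3-iodoprop-2-enal | O=C/C=C\I | intermediate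
7 | (1Z,3S)-1-iodo-5-{[(triethylsilyl)oxy]methyl}hexa-1,5-dien-3-ol | O[C@@H](CC(=C)CO[Si](CC)(CC)CC)/C=C\I | intermediate
8 | (1Z,3S)-1-iodo-5-{[(triethylsilyl)oxy]methyl}hexa-1,5-dien-3-yl acetate | CC(=O)O[C@@H](CC(=C)CO[Si](CC)(CC)CC)/C=C\I | intermediate
9 | (1Z,3S)-5-formyl-1-iodohexa-1,5-dien-3-yl acetate | CC(=O)O[C@@H](CC(=C)C=O)/C=C\I | intermediate
10 | pent-1-en-4-yne | C#CCC=C | starting material
11 | dimethyl[(1E)-2-methylpenta-1,4-dien-1-yl]alumane | C[Al](C)/C=C(\C)CC=C | intermediate (not isolated)
12 | (1Z,3S,6R,7E)-6-hydroxy-1-iodo-8-methyl-5-methylideneundeca-1,7,10-trien-3-yl acetate | CC(=O)O[C@@H](CC(=C)[C@H](O)/C=C(\C)CC=C)/C=C\I | intermediate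
13 | vinylic acylpalladium iodide from 12 (phosphine ligands omitted) | CC(=O)O[C@@H](CC(=C)[C@H](O)/C=C(\C)CC=C)/C=C\C(=O)[Pd]I | intermediate (not isolated)
14 | cyclised alkylpalladium iodide, cyclohexenone with quaternary carbon bearing CH2–Pd (phosphine ligands omitted) | CC(=O)O[C@@H]1C=CC(=O)[C@@]([C@H](O)/C=C(\C)CC=C)(C[Pd]I)C1 | intermediate (not isolated)
15 | homologated acylpalladium iodide (phosphine ligands omitted) | CC(=O)O[C@@H]1C=CC(=O)[C@@]([C@H](O)/C=C(\C)CC=C)(CC(=O)[Pd]I)C1 | intermediate (not isolated)
16 | (1R,5R,9S)-1-[(1E)-2-methylpenta-1,4-dien-1-yl]-3,6-dioxo-2-oxaspiro[4.5]dec-7-en-9-yl acetate | CC(=O)O[C@@H]1C=CC(=O)[C@@]2(CC(=O)O[C@@H]2/C=C(\C)CC=C)C1 | intermediate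
17 | 2-methylbut-3-en-2-ol | CC(C)(O)C=C | starting material
18 | target, (1R,5R,9S)-1-[(1E,4E)-6-hydroxy-2,6-dimethylhepta-1,4-dien-1-yl]-3,6-dioxo-2-oxaspiro[4.5]dec-7-en-9-yl acetate | CC(=O)O[C@@H]1C=CC(=O)[C@@]2(CC(=O)O[C@@H]2/C=C(\C)C/C=C/C(C)(C)O)C1 | target

Total step count: 8. Longest linear sequence: 7 steps (1 → 4 → 7 → 8 → 9 → 12 → 16 → 18; the same length from 5).

Steps most likely to fail

1. Step 7 (key cascade). What may go wrong: Heck-type 5-exo carbopalladation ahead of the first CO insertion, O-acylation of the free C1 hydroxyl by an acylpalladium of a second molecule, or insufficient facial discrimination at the alkene because the unprotected carbinol arm is not large enough to hold the equatorial position. Fallback, setting out from 12 and coming back at 16: 12 is silylated (Et3SiOTf, 2,6-lutidine, CH2Cl2, −78 °C) to the triethylsilyl ether F1, which carries a much larger equatorial arm and no nucleophilic hydroxyl. F1 is cyclised under the established methanol-terminated acylpalladation–methoxycarbonylation conditions (PdCl2(PPh3)2, Et3N, CO 40 atm, MeOH, MeCN–benzene, 80 °C) to the cyclohexenone methyl ester F2. HF·pyridine in THF (then PPTS in benzene at 50 °C if ring closure is slow) removes the silyl ether and lets the freed hydroxyl close the γ-lactone, giving 16.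

2. Step 6. What may go wrong: transfer of methyl instead of alkenyl from aluminium, or low facial selectivity of the catalyst on a 2-substituted acrolein, so that 12 is obtained with poor diastereomeric purity at C6. Fallback, setting out from 12 of low diastereomeric purity and coming back at 12: the material is oxidised with Dess–Martin periodinane (NaHCO3, CH2Cl2, 0 °C) to the cross-conjugated dienone F3. F3 is reduced with (S)-2-methyl-CBS-oxazaborolidine and catecholborane (toluene, −78 °C), the α-branched 1,1-disubstituted vinyl group acting as the large substituent, so that the C6 centre is set by carbonyl reduction instead of by C–C bond formation.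

3. Step 3. What may go wrong: Z-to-E isomerisation of the iodoacrolein during the slow Lewis-acid-catalysed allylation with a 2-substituted stannane. Fallback, setting out from 4 and coming back at 8: the iodoalkene is carried masked as an alkyne. Stannane 4 is added to commercial 3-(trimethylsilyl)prop-2-ynal (C[Si](C)(C)C#CC=O) under the same (S)-BINOL/Ti(OiPr)4 conditions to give the propargylic alcohol F4. Acetylation (Ac2O, pyridine, DMAP) gives the acetate F5. N-Iodosuccinimide with catalytic AgNO3 in DMF exchanges the alkynyl silane for iodine to give the iodoalkyne F6, and cis-selective diimide reduction (2-nitrobenzenesulfonyl hydrazide, Et3N, THF–iPrOH, rt) should deliver the (Z)-vinyl iodide 8.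

Further compounds
F1 | step 7 | (1Z,3S,6R,7E)-1-iodo-8-methyl-5-methylidene-6-[(triethylsilyl)oxy]undeca-1,7,10-trien-3-yl acetate | CC(=O)O[C@@H](CC(=C)[C@H](O[Si](CC)(CC)CC)/C=C(\C)CC=C)/C=C\I
F2 | step 7 | methyl 2-[(1R,5S)-5-(acetyloxy)-1-{(1R,2E)-3-methyl-1-[(triethylsilyl)oxy]hexa-2,5-dien-1-yl}-2-oxocyclohex-3-en-1-yl]acetate | CC(=O)O[C@@H]1C=CC(=O)[C@@]([C@H](O[Si](CC)(CC)CC)/C=C(\C)CC=C)(CC(=O)OC)C1
F3 | step 6 | (1Z,3S,7E)-1-iodo-8-methyl-5-methylidene-6-oxoundeca-1,7,10-trien-3-yl acetate | CC(=O)O[C@@H](CC(=C)C(=O)/C=C(\C)CC=C)/C=C\I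
F4 | step 3 | (3S)-5-{[(triethylsilyl)oxy]methyl}-1-(trimethylsilyl)hex-5-en-1-yn-3-ol | C[Si](C)(C)C#C[C@@H](O)CC(=C)CO[Si](CC)(CC)CC
F5 | step 3 | (3S)-5-{[(triethylsilyl)oxy]methyl}-1-(trimethylsilyl)hex-5-en-1-yn-3-yl acetate | C[Si](C)(C)C#C[C@@H](OC(C)=O)CC(=C)CO[Si](CC)(CC)CC
F6 | step 3 | (3S)-1-iodo-5-{[(triethylsilyl)oxy]methyl}hex-5-en-1-yn-3-yl acetate | IC#C[C@@H](OC(C)=O)CC(=C)CO[Si](CC)(CC)CC
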